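**Plan**

- Retrosynthesis: the first cut is the benzylic CH2–N(lactam) bond of target 8, giving p-quinone methide 6 and pyrrolidin-2-one 4. The second restores the CH2–CO2H bond on going from 6 through o-quinone 5 back to arylacetic acid 3. The three C–Br bonds and the two O-methyl groups then lead back to homoveratric acid 1.
- Forward: the benzene ring (in 1) and the lactam ring (4) are bought intact. Ether cleavage (2) and threefold bromination (3) come first; one electrolysis then exchanges CO2 for the lactam nitrogen at the benzylic carbon, joining the two rings last without closing any ring.
- Enabling feature: with the arene of 8 numbered C1 (CH2N), C2, C3, C6 (Br), C4, C5 (OH), the benzylic carbon sits on C1 para to the C4 hydroxyl of the oxidisable C4/C5 catechol. Every other ring carbon carries bromine, so two-electron oxidation can place electrophilic character only on the exocyclic carbon, as a p-quinone methide.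
- Stereochemistry: the target has no stereocentre and no stereogenic double bond, so nothing has to be set or preserved.

Key step: step 3

Remark on the chemistry: the tribromocatechol of 3 is assumed to be oxidised well below the lactam, the carboxylate and the C–Br bonds, as expected for a catechol; the anode potential is therefore set from a voltammogram of 3 recorded in the electrolysis medium.

**Route**

Step 1
Reactants: 1 3,4-dimethoxyphenylacetic acid (homoveratric acid)
Product: 2 3,4-dihydroxyphenylacetic acid
Conditions: 48% aq HBr, AcOH, reflux, N2
Reagents that add atoms: none
Why: Acid-mediated aryl methyl ether cleavage (O-protonation, then SN2 attack of bromide on the methyl carbon) is the standard way from veratrole derivatives to catechols, and the arylacetic acid side chain offers nothing that hot HBr can attack.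

Step 2
Reactants: 2 3,4-dihydroxyphenylacetic acid
Product: 3 2,3,6-tribromo-4,5-dihydroxyphenylacetic acid
Conditions: Br2 (3.05 equiv), dry AcOH, 15 °C to 40 °C, dark; then aq NaHSO3
Reagents that add atoms: bromine, BrBr
Why: Electrophilic aromatic bromination: each of the three free ring positions of 2 is ortho or para to a catechol hydroxyl, so three equivalents of bromine should fill them all as in the exhaustive bromination of catechol or 4-methylcatechol, while dry acetic acid and the near-stoichiometric charge keep bromine from oxidising the catechol and starting decarboxylation early.

Step 3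
Reactants: 3 2,3,6-tribromo-4,5-dihydroxyphenylacetic acid; 4 pyrrolidin-2-one
Product: 8 1-(2,3,6-tribromo-4,5-dihydroxybenzyl)pyrrolidin-2-one (target), via o-quinone acid 5 (not isolated), via p-quinone methide 6 (not isolated), via O-benzyl lactim ether 7 (not isolated)
Conditions: divided cell, graphite-felt anode, Pt cathode; anolyte Bu4NBF4 (0.1 M), 2,4,6-collidine (3 equiv), dry 4 (20 equiv)/CH2Cl2; catholyte Bu4NBF4, AcOH/CH2Cl2; anode held just past the catechol wave, 2 F/mol, 0 °C; then current off, 35 °C; aq Na2S2O4 wash
Reagents that add atoms: none
Why: Proposed new method: two-electron anodic oxidation of the catechol should give o-quinone 5, whose side chain is a vinylogous β-keto carboxylate (O=C5–C6=C1–CH2–CO2−), so CO2 leaves with the electron pair ending on the C5 oxygen to give p-quinone methide 6, and the exocyclic CH2 of 6 then takes the lactam nitrogen of 4 in a 1,6-addition that restores the arene. The closest known reaction types are the non-Kolbe (Hofer–Moest) anodic decarboxylation of electron-rich arylacetic acids with capture by heteroatom nucleophiles, the oxidative decarboxylation of 3,4-dihydroxyphenylacetic acid through its o-quinone and quinone methide, and amidoalkylation by 4-hydroxybenzyl alcohols and ethers. No ring is closed and no stereocentre is formed. Three selectivities are needed: decarboxylation over benzylic deprotonation in 5 (the bromines at C2 and C6 should hold the CH2–CO2− bond perpendicular to the ring, aligned with the quinone π system, with the C–H bonds near the ring plane), exocyclic over ring attack on 6 (C2, C3 and C6 are brominated and collidine is too hindered to add), and N- over O-alkylation (O-adducts such as lactim ether 7 keep a good leaving group para to the free C4 hydroxyl and should re-ionise to 6 on gentle warming with the collidinium formed, whereas the N-benzyl lactam does not). Over-oxidation of 8 is limited by stopping at 2 F per mole, since any quinone of 8 should re-oxidise unreacted 3 in solution, whose own quinone is removed irreversibly by loss of CO2, and the dithionite wash returns any remaining quinone to the catechol.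

**Compound list**

1 | 3,4-dimethoxyphenylacetic acid (homoveratric acid) | COc1ccc(CC(=O)O)cc1OC | starting material
2 | 3,4-dihydroxyphenylacetic acid | OC(=O)Cc1ccc(O)c(O)c1 | intermediate
3 | 2,3,6-tribromo-4,5-dihydroxyphenylacetic acid | OC(=O)Cc1c(Br)c(O)c(O)c(Br)c1Br | intermediate
4 | pyrrolidin-2-one | O=C1CCCN1 | starting material
5 | 2-(2,5,6-tribromo-3,4-dioxocyclohexa-1,5-dien-1-yl)acetic acid (o-quinone acid, present as its carboxylate) | OC(=O)CC1=C(Br)C(=O)C(=O)C(Br)=C1Br | intermediate (not isolated)
6 | 2,3,5-tribromo-6-hydroxy-4-methylidenecyclohexa-2,5-dien-1-one (p-quinone methide) | C=C1C(Br)=C(O)C(=O)C(Br)=C1Br | intermediate (not isolated)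
7 | 3,4,6-tribromo-5-[(3,4-dihydro-2H-pyrrol-5-yloxy)methyl]benzene-1,2-diol (O-benzyl lactim ether) | Oc1c(O)c(Br)c(Br)c(COC2=NCCC2)c1Br | intermediate (not isolated)
8 | 1-(2,3,6-tribromo-4,5-dihydroxybenzyl)pyrrolidin-2-one | O=C1CCCN1Cc1c(Br)c(O)c(O)c(Br)c1Br | target

**Step count**

Total step count: 3. Longest linear sequence: 3 steps (1 to 2 to 3 to 8); lactam 4 enters in step 3.

**Steps most likely to fail**

Step 3 (proposed new method). Several processes may go wrong:
- The o-quinone may tautomerise by benzylic deprotonation, or be attacked at a brominated ring carbon by addition–elimination, faster than it loses CO2.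
- The quinone methide may be consumed by oxygen nucleophiles or by other catechol molecules in adducts that do not revert.
- The product catechol may be oxidised further at the anode.

The fallback makes the benzylic C–N bond by classical lactam N-alkylation. It sets out from pyrrolidin-2-one 4 and returns to the route at 8. Commercially available 4-methylcatechol would be brominated exhaustively (Br2, AcOH) to 3,4,6-tribromo-5-methylbenzene-1,2-diol F1. Both hydroxyls would be methylated (MeI, K2CO3, DMF) to give 1,2,4-tribromo-5,6-dimethoxy-3-methylbenzene F2. Wohl–Ziegler bromination (NBS, AIBN, PhCF3, reflux) would give 1,2,4-tribromo-3-(bromomethyl)-5,6-dimethoxybenzene F3. The sodium salt of 4 (NaH, THF/DMF, 0 °C) would be alkylated with F3 to give 1-[(2,3,6-tribromo-4,5-dimethoxyphenyl)methyl]pyrrolidin-2-one F4. BBr3 (CH2Cl2, −78 °C to room temperature) would then cleave both methyl ethers to give 8.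

Step 2. Bromine may act as a two-electron oxidant on the brominated catechol, or attack ipso at the carbon para to the C4 hydroxyl, so that the free acid decarboxylates prematurely. The third substitution, at the position flanked by the side chain, may also stop short. The fallback masks the carboxyl group so that CO2 cannot be lost and the bromination can be forced. It sets out from 2 and returns at 3. Fischer esterification (MeOH, cat. H2SO4, reflux) would give methyl 2-(3,4-dihydroxyphenyl)acetate F5. Bromination with an excess of Br2 in AcOH with warming, followed by NaHSO3 to return any quinone to the catechol, would give methyl 2-(2,3,6-tribromo-4,5-dihydroxyphenyl)acetate F6. Acid hydrolysis (6 M HCl, dioxane, reflux, N2) would give 3.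

Step 1. Cleavage of the second ether may be incomplete, and the electron-rich, water-soluble catechol acid may be lost by air oxidation and poor extraction from the hot aqueous acid. The fallback changes the order of events and bypasses 2. It sets out from 1 and returns at 3. Monobromination (Br2, 1 equiv, AcOH, room temperature), para to the C3 methoxy group, would give 2-(2-bromo-4,5-dimethoxyphenyl)acetic acid F7. Anhydrous ether cleavage with BBr3 (CH2Cl2, −78 °C to room temperature) would give the less oxidisable and more easily extracted 2-(2-bromo-4,5-dihydroxyphenyl)acetic acid F8. Two further equivalents of Br2 in dry AcOH would fill the two remaining positions, each ortho to a hydroxyl, to give 3.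

Further compounds
F1 | step 3 | 3,4,6-tribromo-5-methylbenzene-1,2-diol | Cc1c(Br)c(O)c(O)c(Br)c1Br
F2 | step 3 | 1,2,4-tribromo-5,6-dimethoxy-3-methylbenzene | COc1c(OC)c(Br)c(Br)c(C)c1Br
F3 | step 3 | 1,2,4-tribromo-3-(bromomethyl)-5,6-dimethoxybenzene | COc1c(OC)c(Br)c(Br)c(CBr)c1Br
F4 | step 3 | 1-[(2,3,6-tribromo-4,5-dimethoxyphenyl)methyl]pyrrolidin-2-one | COc1c(OC)c(Br)c(Br)c(CN2CCCC2=O)c1Br
F5 | step 2 | methyl 2-(3,4-dihydroxyphenyl)acetate | COC(=O)Cc1ccc(O)c(O)c1
F6 | step 2 | methyl 2-(2,3,6-tribromo-4,5-dihydroxyphenyl)acetate | COC(=O)Cc1c(Br)c(O)c(O)c(Br)c1Br
F7 | step 1 | 2-(2-bromo-4,5-dimethoxyphenyl)acetic acid | COc1cc(Br)c(CC(=O)O)cc1OC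
F8 | step 1 | 2-(2-bromo-4,5-dihydroxyphenyl)acetic acid | OC(=O)Cc1cc(O)c(O)cc1Br
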